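Count the G in this flask against what the substrate will take of it.

the same everywhere: J 0.10 M; E 0.10 M; Q 0.28 mM; D 1.1 mM

| charge | G | remark | time |
|---|---|---|---|
| west | 0.20 M | run made earlier |  |
| south-east | 0.30 M | run made earlier |  |
| flask | 0.400 M |  | 20 min |

- west (time / min: J / %, Z / %): 1.00: 35.0, 22.7; 1.50: 32.8, 25.5; 2.50: 31.9, 27.2; 4.00: 31.2, 27.4; 8.00: 31.7, 27.6; 12.0: 31.9, 27.1
- south-east (time / min: J / %, Z / %): 1.00: 28.0, 32.0; 1.50: 26.1, 35.3; 2.50: 25.0, 37.2; 4.00: 24.6, 38.4; 8.00: 24.9, 37.9; 12.0: 24.4, 38.4

(readings scatter by 0.3 percentage points)

- at 20 min, what has stopped the reaction, if anything has (it is still moving / no working catalyst is left / forward and back rates have come level / G has run out first / all of J has reacted)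
- how much of the J and E together has reacted by 20 min
- how much Z there is at 20 min, in percent of the J and E together charged
- how much E there is at 20 min, in percent of the J and E together charged

- Q is single-handed; J and E are mirror images of each other, charged as a racemate, each of them at the stated concentration
- the numbers in the tables scatter with a standard deviation of 0.3 percentage points
- the reaction counts as stopped when no species that holds the J and E together changes by six tenths of a point or more over the second half of the time

I took D to keep J and E level, a racemisation fast enough to treat as finished at each moment, so that S, the J and E together, is twice J and starts at 0.200 M. I supposed that G leaves in two ways: with Q at a rate proportional to G and S, and by itself at a rate proportional to G. Taking one G for each S used with Q and dividing the two rates removes time, and once G is gone, G charged = fall in S + K·ln(S at start / S at end), where K is the rate constant of the loss by itself over that of the way with Q.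

I read the plateaus from 4.00 min on as G gone, and their readings, J at 31.6% in the west run and 24.6% in the south-east run, give K = 0.275 M and 0.280 M. I carried their mean, 0.278 M, as the loss charge: the G wasted per unit of that logarithm at this Q.

Turned round, taking S down to a quarter of its start asks 0.535 M of G, and this flask holds 0.400 M, so I expected G to go first with J remaining. Putting each answer back into the rule, from half reacted, gave 66.0%, 61.9%, 63.0% and 62.7%. That leaves E at 18.6%. On the plateau readings of the two runs, with E taken equal to J, Z was 74.9% of what reacted, which gives Z 47.0% in this flask.

The forecast said no working catalyst is left, with 47% reacted, Z 47% and E 33.3%, holding that “the catalyst dies in a few minutes”.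

The flask's answer on what stopped it was "G has run out first", with 63.1% reacted, Z 46.8% and E 18.4%. G was the limiting reagent in this flask: at 20.0 min, 0% of the G charged remained against 37% of the J charged.

    J + D ⇌ E + D, rate k1*[D]*[J] forward; the back reaction follows from the equilibrium constant (k = 360 L mol⁻¹ s⁻¹)
    G → L (k = 0.0180 s⁻¹)
    G + Q + E → Q + X (k = 120 L² mol⁻² s⁻¹)
    G + Q + J → Q + Z (k = 350 L² mol⁻² s⁻¹)

The computed conversion, put into the rule, returns K = 0.275 M, beside the 0.278 M carried from the runs.

For the neighbour charged with 1.0 M of G, K gave 94.4% reacted and, on the next pass, 94.6%. The computed neighbour reached 94.7%, with 0% of its G left.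

The numbers in the tables were generated by integration from invented constants, and the scatter is random.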